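## The problem

The target (17) is a flavanone: a chroman-4-one (ring C) fused to ring A, with a 4-hydroxyphenyl ring B at C2. Five of the six ring A carbons are substituted (acyl carbon at C4a, hydroxyl at C5, prenyl at C6, methoxyl at C7, O1 at C8a); only C8 carries hydrogen. The single stereocentre, C2 (S), is benzylic, bound to O1 and β to the C4 ketone. No second centre exists to relay from, so its configuration must come from a catalyst. It can be lost again by reversible opening of ring C to the 2'-hydroxychalcone, quickly under base and more slowly under acid or heat. Ring A poses three regiochemical questions: prenyl at C6 and not C8, methyl on O7 and not O5, and O4' kept distinguishable from both. The prenyl olefin does not tolerate strong acid (it closes onto O5–H to a dimethylchroman), hydrogenation or electrophiles, and the phenols and the flavanone do not tolerate strong base. The enabling feature is that C4 is a lone carbonyl carbon between C4a and C3, while C3, C2 and ring B have, at the flavone oxidation level, the pattern of an arylacetylene. Without the prenyl group, ring A has a mirror plane through C4a and C7, so O1 and O5 are the two equivalent hydroxyls of a 2-iodo-5-methoxyresorcinol; the hydroxyl left unused becomes O5–H, whose only free ortho carbon is C6.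

## Retrosynthesis

**17 from 16.** The two O–CH2 bonds of the methoxymethyl (MOM) acetals on O5 and O4' are cut last. One protic step then frees both phenols. The forward reaction must be mild enough to leave the prenyl olefin and C2 alone.

**16 from 15.** The C2–H and C3–H bonds are removed, leading back to flavone 15. This places the only stereocentre at the penultimate step, after all basic and thermal operations. The neighbouring cut, O1–C2 by asymmetric oxa-Michael closure of a 2'-hydroxychalcone, is reversible and would have to tell two ortho oxygens apart. A C2–aryl cut would need a 2-unsubstituted chromone that the ring-forming step does not deliver. The forward step is a ligand-controlled hydride delivery to C2 that must spare the trisubstituted prenyl olefin and the C4 carbonyl. O5 is capped beforehand so that no acidic phenol quenches the hydride or deactivates the enone as its phenoxide.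

**15 from 14.** Only the O5 MOM group is removed; 14 is the chelated 5-hydroxy-6-prenylflavone.

**14 from 12, 11, and from 9 plus 10.** The C6–C1'' bond is cut by a retro-Claisen shift, which moves the C5 unit to O5 as the 1,1-dimethylallyl ether 12. Direct Friedel–Crafts prenylation would give C6, C8 and O products, and carrying the prenyl group through ring closure would destroy the symmetry of ring A. In 12, C4a is blocked, so the [3,3] shift can only reach C6 and inverts the allyl unit to prenyl. Ether 12 comes from the propargyl ether 11 by semihydrogenation, and 11 from flavone 9 and commercial 3-chloro-3-methylbut-1-yne (10). The Claisen shift is placed before the reduction for two reasons: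
- DBU and 130 °C are harmless to a flavone but not to a flavanone.
- The terminal vinyl group of 12 could be hydrocuprated, whereas the prenyl olefin of 15 cannot.

**9 from 2, 6 and 5.** This is the key cut: C4a–C4, C4–C3 and O1–C2 are broken together. Flavone 9 falls into 2-iodo-5-methoxyresorcinol (2), carbon monoxide (6) and 1-ethynyl-4-(methoxymethoxy)benzene (5). Chalcone or diketone routes need a preformed acetophenone and two or three steps to close ring C. Here three achiral pieces, one of them symmetric, give the ring in one operation. The forward reaction must take up CO before coupling and close the six-membered, not the five-membered, ring.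

**2 from 1; 5 from 4 and 3.** Iodide 2 comes from 5-methoxyresorcinol (1) by iodination between the hydroxyls. Alkyne 5 comes from 4-hydroxybenzaldehyde (3) by MOM protection to 4 and one-carbon homologation. MOM is chosen for O4' because it survives hot amine, DBU, NaH and copper hydride.

## Roads not taken

**Alternative 1:** The C2–C3 bond is cut. A diazoketone on C4a next to an O1 benzyl ether, A1, would be turned by a chiral divalent rhodium carboxylate dimer into a carbene at C3. Insertion into a benzylic C–H bond would close ring C and set C2, giving A2.
- Merits: ring C and the stereocentre arise in one catalytic step at the flavanone oxidation level, with the prenyl group already in place and no flavone to reduce. In this respect it is better than the chosen plan, which needs a separate asymmetric step.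
- Weak points: the carbene carries only an acyl group, the class that gives the lowest selectivities. Attack of the O1 lone pair on the carbene, followed by a [1,2]-benzyl shift, would build a five-membered ring in place of ring C. The prenyl olefin is a carbene trap. A1 needs a fully differentiated ring A and diazoketone formation on a doubly ortho-substituted acid.
- Comparison: the chosen plan offers a symmetric ring A piece and direct precedent for every bond-forming step.

**Alternative 2:** The C4a–C5 bond is cut. A preformed, enantiopure ring C carrying a β-keto ester chain, A3, would be enolised at C8, and the vinylogous enolate would attack the ester through C4a. This closes ring A, which aromatises to A4.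
- Merits: C2 could be set early by asymmetric hetero-Diels–Alder or aldol chemistry, arguably more reliable than a late reduction of a hindered flavone. The prenyl position is fixed by C-alkylation of a β-keto ester, so no aromatic regiochemistry arises. On both points it is as good as or better than the chosen plan.
- Weak points: the most acidic site of A3 is C6–H, so base first makes an enolate that deactivates the ester, and closure needs a dianion. O-cyclisation competes. C2 sits β to a carbonyl under base throughout and can racemise by elimination of O1. A4 has a free O7–H that must be methylated selectively, again under base, and the chain assembly is long.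
- Comparison: the chosen plan never exposes the stereocentre to base and has the shorter linear sequence.

**Alternative 3:** The C3–C4 and O1–C2 bonds are cut. Salicylaldehyde A5, styrene A6 and trimethyl orthoformate A7 would combine under a confined chiral Brønsted acid, through a C4-methoxy ortho-quinone methide, in a [4+2] reaction to give the cis 4-methoxyflavan A8.
- Merits: it is convergent, sets C2 under catalyst control in the ring-forming step, and A6 is simple. On stereochemical economy it is better than the chosen plan.
- Weak points: A8 is at the flavan oxidation level, so C4 must still be oxidised to the ketone in the presence of a prenyl olefin and an electron-rich ring. Strong acid with an orthoester threatens the MOM acetals and can protonate the prenyl olefin. A5 needs three differentiated oxygens and regiodefined formyl and prenyl groups, which costs several steps on a phloroglucinol.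
- Comparison: the chosen plan has the correct C4 oxidation state from carbon monoxide, a symmetric ring A precursor, and uses acid only in the last step.

Key step: step 4

Assumption: copper hydride bound to (S)-DTBM-SEGPHOS is taken to deliver hydride to the face of C2 that gives the S product. Should the sense on a 2-arylchromone be the reverse, the equally available (R)-ligand replaces it and nothing else changes.

## Route

Step 1
Reactants: 1 5-methoxyresorcinol (5-methoxybenzene-1,3-diol)
Product: 2 2-iodo-5-methoxyresorcinol (2-iodo-5-methoxybenzene-1,3-diol)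
Conditions: I2, NaHCO3, THF/H2O (1:1), 0 °C
Reagents that add atoms: iodine, II
Why: Electrophilic aromatic iodination under bicarbonate buffering; as with resorcinol, the carbon flanked by both hydroxyls should react first, and the symmetric product is distinguishable from its isomer by its two equivalent ring protons.

Step 2
Reactants: 3 4-hydroxybenzaldehyde
Product: 4 4-(methoxymethoxy)benzaldehyde
Conditions: MOMCl, K2CO3, acetone, 0 °C to rt
Reagents that add atoms: chloromethyl methyl ether, COCCl
Why: Williamson-type O-alkylation of an acidic para-formyl phenol; the MOM acetal is chosen because it is inert to the amine, base and hydride steps that follow.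

Step 3
Reactants: 4 4-(methoxymethoxy)benzaldehyde
Product: 5 1-ethynyl-4-(methoxymethoxy)benzene
Conditions: dimethyl (1-diazo-2-oxopropyl)phosphonate, K2CO3, MeOH, rt
Reagents that add atoms: dimethyl (1-diazo-2-oxopropyl)phosphonate, COP(=O)(OC)C(=[N+]=[N-])C(C)=O
Why: Seyferth–Gilbert homologation in the Ohira–Bestmann variant, which turns aryl aldehydes into terminal alkynes under mild carbonate conditions that leave the MOM ether untouched.

Step 4
Reactants: 2 2-iodo-5-methoxyresorcinol, 6 carbon monoxide, 5 1-ethynyl-4-(methoxymethoxy)benzene
Product: 9 5-hydroxy-7-methoxy-2-[4-(methoxymethoxy)phenyl]-4H-chromen-4-one, via aryl ynone 7 (not isolated), via diethylamino enone 8 (not isolated)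
Conditions: PdCl2(dppf) (5 mol%), CO (20 atm), Et2NH, 120 °C, autoclave
Reagents that add atoms: none
Why: PdCl2(dppf) is reduced in the amine to zerovalent palladium, which inserts into the C4a–I bond of 2; CO insertion gives an aroylpalladium iodide, the amine-deprotonated alkyne 5 replaces iodide, and reductive elimination forms C4a–C4 and C4–C3 as ynone 7. Diethylamine adds to 7 at C2 to give enaminone 8, and one of the two equivalent ortho hydroxyls attacks C2 and expels the amine, forming O1–C2. Ring C thus closes by a 6-endo-trig addition–elimination on 8, a net 6-endo-dig closure of the ynone that the Baldwin rules allow. The closest known reaction type is the palladium-catalysed carbonylative Sonogashira coupling of 2-iodophenols with terminal alkynes in a secondary amine, which ends in flavones. No stereocentre is formed. Carbonylative coupling must win over direct coupling (which would lead to a 2-arylbenzofuran); the high CO pressure and the ready migration of an electron-rich aryl group to CO should secure this. The flavone must win over the five-membered aurone; routing the closure through the amine adduct, in which only C2 is electrophilic, should secure this. The choice between O1 and O5 needs no control because the mirror symmetry of 2 makes the two hydroxyls identical, and the unused one ends as the chelated O5–H.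

Step 5
Reactants: 9 5-hydroxy-7-methoxy-2-[4-(methoxymethoxy)phenyl]-4H-chromen-4-one, 10 3-chloro-3-methylbut-1-yne
Product: 11 7-methoxy-2-[4-(methoxymethoxy)phenyl]-5-[(2-methylbut-3-yn-2-yl)oxy]-4H-chromen-4-one
Conditions: DBU, CuCl2 (cat.), MeCN, 0 °C to rt
Reagents that add atoms: none
Why: Copper-catalysed propargylic etherification of a phenol with a tertiary propargylic chloride: a copper acetylide ionises to a copper allenylidene that the phenoxide captures at the tertiary carbon. DBU breaks the O5–H to O4 hydrogen bond by full deprotonation, and O5 is the only free hydroxyl.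

Step 6
Reactants: 11 7-methoxy-2-[4-(methoxymethoxy)phenyl]-5-[(2-methylbut-3-yn-2-yl)oxy]-4H-chromen-4-one
Product: 12 7-methoxy-2-[4-(methoxymethoxy)phenyl]-5-[(2-methylbut-3-en-2-yl)oxy]-4H-chromen-4-one
Conditions: H2 (1 atm), Pd/CaCO3 poisoned with Pb(OAc)2, quinoline, EtOAc, rt
Reagents that add atoms: none
Why: Lindlar semihydrogenation of a terminal alkyne to the vinyl group; the trisubstituted, donor-substituted C2=C3 bond of the pyranone is not reduced by the poisoned catalyst.

Step 7
Reactants: 12 7-methoxy-2-[4-(methoxymethoxy)phenyl]-5-[(2-methylbut-3-en-2-yl)oxy]-4H-chromen-4-one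
Product: 14 5-hydroxy-7-methoxy-2-[4-(methoxymethoxy)phenyl]-6-(3-methylbut-2-en-1-yl)-4H-chromen-4-one, via ring A dienone 13 (not isolated)
Conditions: PhNEt2, 130 °C
Reagents that add atoms: none
Why: Aromatic Claisen rearrangement: the 1,1-dimethylallyl group moves by a [3,3] shift with allylic inversion from O5 to C6, the only free ortho carbon (C4a is blocked), and so arrives as the prenyl group. Tautomerisation of dienone 13 restores ring A, and the re-formed O5–H to O4 chelate adds driving force.

Step 8
Reactants: 14 5-hydroxy-7-methoxy-2-[4-(methoxymethoxy)phenyl]-6-(3-methylbut-2-en-1-yl)-4H-chromen-4-one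
Product: 15 7-methoxy-5-(methoxymethoxy)-2-[4-(methoxymethoxy)phenyl]-6-(3-methylbut-2-en-1-yl)-4H-chromen-4-one
Conditions: NaH, MOMCl, DMF, 0 °C to rt
Reagents that add atoms: chloromethyl methyl ether, COCCl
Why: O-alkylation of the sodium phenoxide; full deprotonation with NaH is used because O5–H is chelated and flanked by the carbonyl and the prenyl group.

Step 9
Reactants: 15 7-methoxy-5-(methoxymethoxy)-2-[4-(methoxymethoxy)phenyl]-6-(3-methylbut-2-en-1-yl)-4H-chromen-4-one
Product: 16 (2S)-7-methoxy-5-(methoxymethoxy)-2-[4-(methoxymethoxy)phenyl]-6-(3-methylbut-2-en-1-yl)chroman-4-one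
Conditions: Cu(OAc)2·H2O (5 mol%), (S)-DTBM-SEGPHOS (5.5 mol%), HSiMe(OEt)2, t-BuOH, toluene, −10 °C to rt
Reagents that add atoms: none
Why: Copper hydride catalysed asymmetric conjugate reduction, a reaction known for 2-substituted chromones: the bisphosphine-bound copper hydride adds hydrogen to C2 from the face set by the ligand, so the 2S centre arises by catalyst control, and t-BuOH protonates the copper enolate at C3 before it can open ring C. The trisubstituted prenyl olefin, the MOM acetals and the hindered, electron-rich C4 ketone should not react.

Step 10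
Reactants: 16 (2S)-7-methoxy-5-(methoxymethoxy)-2-[4-(methoxymethoxy)phenyl]-6-(3-methylbut-2-en-1-yl)chroman-4-one
Product: 17 (2S)-5-hydroxy-2-(4-hydroxyphenyl)-7-methoxy-6-(3-methylbut-2-en-1-yl)chroman-4-one
Conditions: 3 M aq. HCl, MeOH, 40 °C
Reagents that add atoms: none
Why: Acid-catalysed acetal exchange with methanol removes both MOM groups, the one on O5 fastest because the chelated phenol is a good leaving group. Dilute acid at mild temperature is the usual end-game for prenylated flavanones and should leave the prenyl olefin and C2 unchanged.

## Compound list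

1 | 5-methoxyresorcinol (5-methoxybenzene-1,3-diol) | COc1cc(O)cc(O)c1 | starting material
2 | 2-iodo-5-methoxybenzene-1,3-diol | COc1cc(O)c(I)c(O)c1 | intermediate
3 | 4-hydroxybenzaldehyde | O=Cc1ccc(O)cc1 | starting material
4 | 4-(methoxymethoxy)benzaldehyde | COCOc1ccc(C=O)cc1 | intermediate
5 | 1-ethynyl-4-(methoxymethoxy)benzene | C#Cc1ccc(OCOC)cc1 | intermediate
6 | carbon monoxide | [C-]#[O+] | starting material
7 | 1-(2,6-dihydroxy-4-methoxyphenyl)-3-[4-(methoxymethoxy)phenyl]prop-2-yn-1-one | COc1cc(O)c(C(=O)C#Cc2ccc(OCOC)cc2)c(O)c1 | intermediate
8 | 3-(diethylamino)-1-(2,6-dihydroxy-4-methoxyphenyl)-3-[4-(methoxymethoxy)phenyl]prop-2-en-1-one | CCN(CC)C(=CC(=O)c1c(O)cc(OC)cc1O)c1ccc(OCOC)cc1 | intermediate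
9 | 5-hydroxy-7-methoxy-2-[4-(methoxymethoxy)phenyl]-4H-chromen-4-one | COc1cc(O)c2c(=O)cc(-c3ccc(OCOC)cc3)oc2c1 | intermediate
10 | 3-chloro-3-methylbut-1-yne | CC(C)(Cl)C#C | starting material
11 | 7-methoxy-2-[4-(methoxymethoxy)phenyl]-5-[(2-methylbut-3-yn-2-yl)oxy]-4H-chromen-4-one | COc1cc(OC(C)(C)C#C)c2c(=O)cc(-c3ccc(OCOC)cc3)oc2c1 | intermediate
12 | 7-methoxy-2-[4-(methoxymethoxy)phenyl]-5-[(2-methylbut-3-en-2-yl)oxy]-4H-chromen-4-one | COc1cc(OC(C)(C)C=C)c2c(=O)cc(-c3ccc(OCOC)cc3)oc2c1 | intermediate
13 | 7-methoxy-2-[4-(methoxymethoxy)phenyl]-6-(3-methylbut-2-en-1-yl)-4H-chromene-4,5(6H)-dione | COC1=CC2=C(C(=O)C1CC=C(C)C)C(=O)C=C(c1ccc(OCOC)cc1)O2 | intermediate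
14 | 5-hydroxy-7-methoxy-2-[4-(methoxymethoxy)phenyl]-6-(3-methylbut-2-en-1-yl)-4H-chromen-4-one | COc1cc2oc(-c3ccc(OCOC)cc3)cc(=O)c2c(O)c1CC=C(C)C | intermediate
15 | 7-methoxy-5-(methoxymethoxy)-2-[4-(methoxymethoxy)phenyl]-6-(3-methylbut-2-en-1-yl)-4H-chromen-4-one | COCOc1c(CC=C(C)C)c(OC)cc2oc(-c3ccc(OCOC)cc3)cc(=O)c12 | intermediate
16 | (2S)-7-methoxy-5-(methoxymethoxy)-2-[4-(methoxymethoxy)phenyl]-6-(3-methylbut-2-en-1-yl)chroman-4-one | COc1cc2c(c(OCOC)c1CC=C(C)C)C(=O)C[C@@H](c1ccc(OCOC)cc1)O2 | intermediate
17 | (2S)-5-hydroxy-2-(4-hydroxyphenyl)-7-methoxy-6-(3-methylbut-2-en-1-yl)chroman-4-one | COc1cc2c(c(O)c1CC=C(C)C)C(=O)C[C@@H](c1ccc(O)cc1)O2 | target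

## Step count and risks

Total step count: 10. Longest linear sequence: 9 steps (from 3 through steps 2 to 10); the branch from 1 joins at step 4.

**Step 4 (key step).** The electron-rich, doubly ortho-substituted iodide may couple with the alkyne before CO is taken up and then close a five-membered ring. Diethylamine may intercept the aroylpalladium species (aminocarbonylation), or the iodide may be reduced. Fallback: the route is left at 4 and rejoined at 9. Claisen–Schmidt condensation of 4 with purchased 1-(2,6-dihydroxy-4-methoxyphenyl)ethan-1-one F1 (KOH, EtOH, rt) should give (E)-1-(2,6-dihydroxy-4-methoxyphenyl)-3-[4-(methoxymethoxy)phenyl]prop-2-en-1-one F2. Oxidative cyclisation of F2 with catalytic I2 in DMSO at 120 °C should then close O1–C2 and dehydrogenate to 9. The C4 carbon then comes from the acetophenone and not from CO.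

**Step 5.** O-Alkylation of a peri-carbonyl, chelated phenoxide by a tertiary electrophile may be slow, so that elimination of HCl from 10 outruns etherification. Fallback: from 9, rejoining at 14 and bypassing steps 5 to 7. Iodination ortho to the free hydroxyl with BnMe3N·ICl2 and CaCO3 in CH2Cl2/MeOH should give 5-hydroxy-6-iodo-7-methoxy-2-[4-(methoxymethoxy)phenyl]-4H-chromen-4-one F3. Stille coupling of F3 with purchased tributyl(3-methylbut-2-en-1-yl)stannane F4 (Pd(PPh3)4, DMF, 90 °C) should then place the prenyl group at C6 and give 14.

**Step 9.** Hydride delivery to a β,β-disubstituted, donor-substituted enone next to a 5-alkoxy group may be slow or poorly face-selective. The copper enolate may also open ring C by elimination of O1, eroding the enantiomeric purity, or the C4 ketone may be reduced further. Fallback: from 15, rejoining at 16. Conjugate reduction with LiBH(s-Bu)3 in THF at −78 °C should give racemic 7-methoxy-5-(methoxymethoxy)-2-[4-(methoxymethoxy)phenyl]-6-(3-methylbut-2-en-1-yl)chroman-4-one F5. Kinetic resolution by asymmetric transfer hydrogenation ([Cp*RhCl((R,R)-TsDPEN)], HCO2H/Et3N, EtOAc; catalyst enantiomer chosen to consume the 2R ketone) should reduce that enantiomer to (2R,4R)-7-methoxy-5-(methoxymethoxy)-2-[4-(methoxymethoxy)phenyl]-6-(3-methylbut-2-en-1-yl)chroman-4-ol F6. The unreacted 2S ketone 16 is then separated by chromatography, at the cost of half the material.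

**Step 1.** Iodination may occur in part between a hydroxyl and the methoxyl, or twice, and the electron-rich iodide may lose iodine on standing. Fallback: from 1, rejoining at 2. Protection with MOMCl and i-Pr2NEt should give 1-methoxy-3,5-bis(methoxymethoxy)benzene F7. Directed ortho-lithiation between the two acetal groups (n-BuLi, THF, 0 °C) and quenching with I2 should give 2-iodo-5-methoxy-1,3-bis(methoxymethoxy)benzene F8, and brief treatment with HCl in MeOH at rt should release 2.

**Step 10.** The conditions needed for the slower O4' acetal may protonate the prenyl olefin, which then adds O5–H or methanol, and may cause partial racemisation by acid-mediated opening of ring C. Fallback: from 14, rejoining at 17, so that acid is used before the stereocentre exists.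
- HCl in MeOH on 14 should give 5-hydroxy-2-(4-hydroxyphenyl)-7-methoxy-6-(3-methylbut-2-en-1-yl)-4H-chromen-4-one F9.
- TBSOTf and 2,6-lutidine should give 5-(tert-butyldimethylsilyloxy)-2-[4-(tert-butyldimethylsilyloxy)phenyl]-7-methoxy-6-(3-methylbut-2-en-1-yl)-4H-chromen-4-one F10.
- The copper hydride reduction of step 9 should give (2S)-5-(tert-butyldimethylsilyloxy)-2-[4-(tert-butyldimethylsilyloxy)phenyl]-7-methoxy-6-(3-methylbut-2-en-1-yl)chroman-4-one F11.
- Bu4NF buffered with AcOH in THF at 0 °C should release 17 without acid.

## Further compounds

F1 | step 4 | 1-(2,6-dihydroxy-4-methoxyphenyl)ethan-1-one (purchased) | COc1cc(O)c(C(C)=O)c(O)c1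
F2 | step 4 | (E)-1-(2,6-dihydroxy-4-methoxyphenyl)-3-[4-(methoxymethoxy)phenyl]prop-2-en-1-one | COc1cc(O)c(C(=O)/C=C/c2ccc(OCOC)cc2)c(O)c1
F3 | step 5 | 5-hydroxy-6-iodo-7-methoxy-2-[4-(methoxymethoxy)phenyl]-4H-chromen-4-one | COc1cc2oc(-c3ccc(OCOC)cc3)cc(=O)c2c(O)c1I
F4 | step 5 | tributyl(3-methylbut-2-en-1-yl)stannane (purchased) | CCCC[Sn](CCCC)(CCCC)CC=C(C)C
F5 | step 9 | racemic 7-methoxy-5-(methoxymethoxy)-2-[4-(methoxymethoxy)phenyl]-6-(3-methylbut-2-en-1-yl)chroman-4-one | COc1cc2c(c(OCOC)c1CC=C(C)C)C(=O)CC(c1ccc(OCOC)cc1)O2
F6 | step 9 | (2R,4R)-7-methoxy-5-(methoxymethoxy)-2-[4-(methoxymethoxy)phenyl]-6-(3-methylbut-2-en-1-yl)chroman-4-ol | COc1cc2c(c(OCOC)c1CC=C(C)C)[C@H](O)C[C@H](c1ccc(OCOC)cc1)O2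
F7 | step 1 | 1-methoxy-3,5-bis(methoxymethoxy)benzene | COCOc1cc(OC)cc(OCOC)c1
F8 | step 1 | 2-iodo-5-methoxy-1,3-bis(methoxymethoxy)benzene | COCOc1cc(OC)cc(OCOC)c1I
F9 | step 10 | 5-hydroxy-2-(4-hydroxyphenyl)-7-methoxy-6-(3-methylbut-2-en-1-yl)-4H-chromen-4-one | COc1cc2oc(-c3ccc(O)cc3)cc(=O)c2c(O)c1CC=C(C)C
F10 | step 10 | 5-(tert-butyldimethylsilyloxy)-2-[4-(tert-butyldimethylsilyloxy)phenyl]-7-methoxy-6-(3-methylbut-2-en-1-yl)-4H-chromen-4-one | COc1cc2oc(-c3ccc(O[Si](C)(C)C(C)(C)C)cc3)cc(=O)c2c(O[Si](C)(C)C(C)(C)C)c1CC=C(C)C
F11 | step 10 | (2S)-5-(tert-butyldimethylsilyloxy)-2-[4-(tert-butyldimethylsilyloxy)phenyl]-7-methoxy-6-(3-methylbut-2-en-1-yl)chroman-4-one | COc1cc2c(c(O[Si](C)(C)C(C)(C)C)c1CC=C(C)C)C(=O)C[C@@H](c1ccc(O[Si](C)(C)C(C)(C)C)cc1)O2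
A1 | alternative 1 | 2-(2-diazoacetyl)-3-{[4-(tert-butyldimethylsilyloxy)benzyl]oxy}-5-methoxy-6-(3-methylbut-2-en-1-yl)phenyl acetate | COc1cc(OCc2ccc(O[Si](C)(C)C(C)(C)C)cc2)c(C(=O)C=[N+]=[N-])c(OC(C)=O)c1CC=C(C)C
A2 | alternative 1 | 5-acetate 4'-tert-butyldimethylsilyl ether of the (S)-target | COc1cc2c(c(OC(C)=O)c1CC=C(C)C)C(=O)C[C@@H](c1ccc(O[Si](C)(C)C(C)(C)C)cc1)O2
A3 | alternative 2 | methyl 4-{(2S)-2-[4-(methoxymethoxy)phenyl]-4-oxo-3,4-dihydro-2H-pyran-6-yl}-2-(3-methylbut-2-en-1-yl)-3-oxobutanoate | COC(=O)C(CC=C(C)C)C(=O)CC1=CC(=O)C[C@@H](c2ccc(OCOC)cc2)O1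
A4 | alternative 2 | (S)-6-prenylnaringenin 4'-methoxymethyl ether | Oc1cc2c(c(O)c1CC=C(C)C)C(=O)C[C@@H](c1ccc(OCOC)cc1)O2
A5 | alternative 3 | 2-hydroxy-4-methoxy-6-(methoxymethoxy)-5-(3-methylbut-2-en-1-yl)benzaldehyde | COc1cc(O)c(C=O)c(OCOC)c1CC=C(C)C
A6 | alternative 3 | 1-ethenyl-4-(methoxymethoxy)benzene | C=Cc1ccc(OCOC)cc1
A7 | alternative 3 | trimethyl orthoformate | COC(OC)OC
A8 | alternative 3 | (2S,4S)-4,7-dimethoxy-5,4'-bis(methoxymethoxy)-6-prenylflavan | COc1cc2c(c(OCOC)c1CC=C(C)C)[C@@H](OC)C[C@@H](c1ccc(OCOC)cc1)O2
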